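## Structural features

The target 20 is a (2S)-flavanone. Ring A (C4a–C8a) is a phloroglucinol core with free hydroxyls at C5 and C7 and a 3-hydroxy-3-methylbutyl chain at C8; ring C (O1, C2, C3, C4) is the dihydropyranone; ring B, joined to C2 through C1′, carries a free 2′-hydroxyl and a 2,2-dimethyl-2H-pyran ring D fused across C4′–C5′ with its oxygen on C4′. C2 is the only stereocentre and has no stereogenic neighbour, but it sits between the acidic C3 methylene and an aryl ring with ortho and para oxygen donors. The C2–O1 bond is therefore fragile in both directions: base opens ring C to the achiral chalcone, and acid can ionise C2. Two further groups are acid-sensitive: the styrenic ring D alkene, and the tertiary alcohol, which would close onto the neighbouring C7 hydroxyl to a dimethylchroman. The C8a oxygen is flanked on both sides (C8 chain, C4a carbon), so the enantioselective C2–O1 bond formation must succeed at a di-ortho-substituted phenol. The real difficulty is the order of events: ring C must be closed without base, no palladium or Lewis acid may meet the allylic aryl ether once C2 is set, and the final unmasking must avoid both base and strong acid. The key step uses the C3–C4 bond: C4 is a ketone carbon and C3 is a methylene bonded directly to C2, so C3=C4 can be drawn as an enol ether double bond. Its C3 end is the inner carbon of a vinyl group on C2 (the vinyl group sits on C2, not on C3), and its C4 end is a 1-silyloxyvinyl group on C4a, which brings C4 in at the ketone oxidation level.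

## Logic of the disconnections

20 ⇒ 19. Five O–Si bonds are cut (two aryl triisopropylsilyl ethers, one aryl tert-butyldimethylsilyl ether, one tertiary triethylsilyl ether, one enol triethylsilyl ether). Making every masking group silicon-based lets one buffered fluoride treatment release three phenols, the tertiary alcohol and the C4 ketone together. Acid-labile acetals are avoided because their removal would need acid strong enough to endanger the tertiary alcohol, ring D and C2. The forward step must not generate a free enolate or phenoxide.

19 ⇒ 18. The C3=C4 double bond is cut by retro-metathesis into a vinyl group on C2 and a 1-(triethylsilyloxy)vinyl group on C4a. This opens ring C and reduces the problem to an aryl methyl ketone bearing a chiral allylic aryl ether. The forward step requires the ruthenium carbene to load on the vinyl group, close onto a hindered 1,1-disubstituted enol ether, and leave ring D and C2 alone.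

18 ⇒ 17. The enol O–Si and tertiary O–Si bonds are cut, returning the methyl ketone. The enol ether is made by enolate silylation and not by cross-coupling on an aryl halide, so no zerovalent palladium (which ionises allylic aryl ethers) and no tin reagent is used after the stereocentre exists. The forward step needs a base that removes the ketone α-proton but not the C2–H, and no Lewis acid.

17 ⇒ 5 + 16. The C2–O1 bond is cut. This is the convergent union of the ring A and ring B halves and the point where C2 is set, by iridium-catalysed allylic etherification of the linear carbonate 16 with the phenol of 5. The forward step must be branched-selective and enantioselective with a di-ortho-substituted, hydrogen-bonded phenoxide and an ortho-substituted cinnamyl unit.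

16 ⇒ 15 ⇒ 14 ⇒ 12 + 13. The carbonate C–O bond, the ester oxidation level and the C1′–Cα bond are cut in turn, back to an aryl bromide and an acrylate. The Heck step must give the E alkene and ignore the ring D alkene.

12 ⇒ 10 ⇒ 9 ⇒ 6 + 7. The ring D alkene is taken back to a ketone, the silyl ether to the phenol, and the chromanone to a resorcinol and a C5 acid (aryl–acyl C–C bond and O–C(CH3)2 bond). Ring D is thus built at the very start from bulk chemicals, with the linear fusion fixed by the substituent pattern of 6: acylation para to one hydroxyl places bromine at the future C1′ and the free hydroxyl at the future C2′.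

5 ⇒ 4 ⇒ 3 ⇒ 1 + 2. The tertiary C–O bond (hydration of a prenyl group), two aryl O–Si bonds and the C8–CH2 bond are cut, back to the symmetric triol 1 and the allylic bromide 2. The symmetry of 1 makes the C-alkylation regiochemically unambiguous, and the acetyl group (future C4 plus the carbon lost as ethene) is present from the first step, so ring A never needs halogenation. The forward demand is selective silylation of two of three hydroxyls and a hydration that forms no carbocation next to a free phenol.

## Other disconnections considered

Alternative 1: Ring A by Diels–Alder benzannulation. The cut is C4a–C5 and C8–C8a, so ring A is made last. In the forward step the (2S)-sulfinyl dihydropyranone A2 (ring C with ring B attached) and the 4-alkyl bis(silyloxy)diene A3 would undergo cycloaddition, sulfoxide elimination and loss of methanol on heating to give flavanone A1.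

- In its favour: the ring A pattern (chain at C8, oxygens at C5 and C7) is written into the polarity of A3, so no phloroglucinol hydroxyls need to be told apart. This is better than the chosen plan, whose steps 1 and 2 rely on selective mono-alkylation and selective silylation. The ring A phenols emerge free, and the key step needs no transition metal.
- Against it: C2 must be set when A2 is made and must then survive sulfenylation, oxidation and heating. A2 is a β-alkoxy enone that can open by retro-oxa-Michael reaction. A3 is a hindered, geometrically ill-defined and moisture-sensitive diene. Sulfenic acid is released next to ring D. A1 still needs two unmasking operations (zerovalent palladium deallylation, fluoride).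
- Comparison: equal in principle on C2 (a catalytic asymmetric step upstream in both), worse on thermal stress at C2, better on ring A regiocontrol. Step count is about equal, since A2 and A3 each need several steps.

Alternative 2: Ring D last by thermal propargyl ether cascade. The cut is C5′–CH= and O–C(CH3)2 in ring D. In the forward step the 4′-O-(1,1-dimethylpropargyl) ether A5 of an otherwise complete silylated flavanone would be heated to about 140 °C, giving A4 by aromatic propargyl Claisen rearrangement, 1,5-hydrogen shift and oxa-6π electrocyclisation.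

- In its favour: the ring D alkene is absent during all earlier chemistry, so metathesis would have one alkene fewer to consider and acid or hydrogenation could be used freely. On this point it is better than the chosen plan. The step needs no reagent.
- Against it: the rearrangement can end at C3′ or C5′, and C3′, lying between two oxygens, is electronically favoured; only the bulk of the 2′-silyl ether argues for C5′. In the chosen plan the linear fusion is fixed by bromine in 6, which is more secure. Heating a (2S)-flavanone at 140 °C risks racemisation through the chalcone and silyl migration. The 4′-oxygen must be unmasked selectively among four silylated oxygens. The disconnection does not make ring C or set C2, so it must be combined with another ring C strategy.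
- Comparison: equal on the final deprotection (silyl ethers, fluoride). It is longer by about three late steps than the two early ring D steps (4 and 6) of the chosen plan.

Alternative 3: Oxa-(4+2) union of a ring A quinone methide and a hydroxystyrene. The cut is C3–C4 and O1–C2. In the forward step salicylaldehyde A7, activated by trimethyl orthoformate and a confined chiral phosphoric acid, and ortho-hydroxystyrene A8 would combine to the 2,4-cis-4-methoxyflavan A6.

- In its favour: it is the most convergent option. Ring C and C2 are made in one catalytic enantioselective step from two simple halves, the 2′-hydroxyl needs no protection, and no stereocentre is carried. On convergence and key-stage step count it is better than the chosen plan.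
- Against it: A6 is at the flavan oxidation level. C4–OMe must be oxidised to the ketone in the presence of the ring D alkene, three electron-rich arenes and a free phenol, which is a poor prospect for benzylic oxidation. The acidic medium endangers the tertiary alcohol of A7, which sits next to the free phenol and can close to a chroman. The trioxygenated quinone methide is strongly stabilised and sluggish. The ring D alkene of A8 is a second electron-rich styrene.
- Comparison: equal on the source of stereocontrol (catalyst in both) and on mildness of the last unmasking (zerovalent palladium deallylation against fluoride). It is worse on redox economy, because the chosen plan delivers C4 as a masked ketone. It is shorter up to ring C but longer after it.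

Key step: step 12

Assumption: the iridium catalyst built from the (Sa,Sc,Sc) phosphoramidite is taken to deliver aryloxides to the face of the 1-arylallyl terminus that gives the (S) ether, as for simple cinnamyl carbonates; the ortho-silyloxy group is assumed not to reverse this sense. Compounds 1, 2, 6, 7 and 13 are commercial.

## Route

Step 1
Reactants: 1 1-(2,4,6-trihydroxyphenyl)ethan-1-one; 2 1-bromo-3-methylbut-2-ene
Product: 3 1-[2,4,6-trihydroxy-3-(3-methylbut-2-en-1-yl)phenyl]ethan-1-one
Conditions: DBU (1.0 equiv), THF, 0 → 25 °C
Reagents that add atoms: none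
Why: C-alkylation of a phloroglucinol-type phenoxide (an ambident vinylogous enolate) with an allylic bromide; the two free ring positions of 1 are equivalent, so mono-C-prenylation can give only one regioisomer, and limiting 2 to one equivalent should hold back double and O-alkylation.

Step 2
Reactants: 3 1-[2,4,6-trihydroxy-3-(3-methylbut-2-en-1-yl)phenyl]ethan-1-one
Product: 4 1-[2-hydroxy-3-(3-methylbut-2-en-1-yl)-4,6-bis(triisopropylsilyloxy)phenyl]ethan-1-one
Conditions: TIPSCl (2.2 equiv), imidazole, DMF, 0 → 25 °C
Reagents that add atoms: triisopropylsilyl chloride, CC(C)[Si](Cl)(C(C)C)C(C)C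
Why: Phenol silylation under steric control: the C4 hydroxyl (para to acetyl, most acidic) and the C6 hydroxyl (one open flank) should react, while the C2 hydroxyl, wedged between acetyl and prenyl and hydrogen-bonded to the carbonyl, should stay free; the bulk of the triisopropylsilyl group enforces the distinction.

Step 3
Reactants: 4 1-[2-hydroxy-3-(3-methylbut-2-en-1-yl)-4,6-bis(triisopropylsilyloxy)phenyl]ethan-1-one
Product: 5 1-[2-hydroxy-3-(3-hydroxy-3-methylbutyl)-4,6-bis(triisopropylsilyloxy)phenyl]ethan-1-one
Conditions: Co(acac)2 (20 mol%), PhSiH3, O2 (1 atm), THF, 25 °C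
Reagents that add atoms: dioxygen, O=O
Why: Mukaiyama hydration (hydrogen-atom transfer from a cobalt hydride, capture of the tertiary radical by O2, reduction of the peroxide by silane) should give the Markovnikov tertiary alcohol; no carbocation forms, so the neighbouring phenol cannot close to a chroman as it would under acid, and the aryl ketone and silyl ethers are untouched.

Step 4
Reactants: 6 4-bromobenzene-1,3-diol; 7 3-methylbut-2-enoic acid
Product: 9 6-bromo-7-hydroxy-2,2-dimethylchroman-4-one, via aryl enone 8 (not isolated)
Conditions: P2O5, MeSO3H, 70 °C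
Reagents that add atoms: none
Why: Friedel–Crafts acylation followed by intramolecular oxa-Michael addition: acylation should occur at C6 of 6 (para to one hydroxyl, ortho to the other, the only unhindered activated position) and the ortho hydroxyl then closes the 2,2-dimethylchromanone, placing bromine at C6 and the free hydroxyl at C7.

Step 5
Reactants: 9 6-bromo-7-hydroxy-2,2-dimethylchroman-4-one
Product: 10 6-bromo-7-(tert-butyldimethylsilyloxy)-2,2-dimethylchroman-4-one
Conditions: TBSCl, imidazole, DMF, 25 °C
Reagents that add atoms: tert-butyldimethylsilyl chloride, CC(C)(C)[Si](C)(C)Cl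
Why: Standard phenol silylation; the ether masks the future 2′-hydroxyl, prevents phenoxide deactivation of the ketone in the reduction, and is later removed by fluoride.

Step 6
Reactants: 10 6-bromo-7-(tert-butyldimethylsilyloxy)-2,2-dimethylchroman-4-one
Product: 12 (6-bromo-2,2-dimethyl-2H-chromen-7-yl)oxy(tert-butyl)dimethylsilane, via chroman-4-ol 11 (not isolated)
Conditions: NaBH4, MeOH/THF, 0 °C; then TsOH·H2O (5 mol%), toluene, 50 °C
Reagents that add atoms: none
Why: Borohydride reduction of the aryl ketone, then acid-catalysed E1 dehydration of the benzylic alcohol, whose cation is stabilised by the para silyloxy group and the ortho ring oxygen, so a trace of acid at mild temperature should suffice and the aryl silyl ether should survive; the alkene can only form toward C3 because C4a is aromatic.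

Step 7
Reactants: 12 (6-bromo-2,2-dimethyl-2H-chromen-7-yl)oxy(tert-butyl)dimethylsilane; 13 methyl prop-2-enoate
Product: 14 methyl (2E)-3-[7-(tert-butyldimethylsilyloxy)-2,2-dimethyl-2H-chromen-6-yl]prop-2-enoate
Conditions: Pd2(dba)3 (2 mol%), [HP(t-Bu)3]BF4 (8 mol%), Cy2NMe, 1,4-dioxane, 80 °C
Reagents that add atoms: none
Why: Heck reaction of an electron-rich ortho-substituted aryl bromide under a bulky trialkylphosphine zerovalent palladium catalyst; syn insertion and syn β-hydride elimination should give the E enoate, and the internal ring D alkene next to a quaternary carbon is too hindered to insert.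

Step 8
Reactants: 14 methyl (2E)-3-[7-(tert-butyldimethylsilyloxy)-2,2-dimethyl-2H-chromen-6-yl]prop-2-enoate
Product: 15 (2E)-3-[7-(tert-butyldimethylsilyloxy)-2,2-dimethyl-2H-chromen-6-yl]prop-2-en-1-ol
Conditions: i-Bu2AlH (2.3 equiv), CH2Cl2, −78 °C
Reagents that add atoms: none
Why: 1,2-reduction of the enoate by the aluminium hydride at low temperature should give the E allylic alcohol with the alkene geometry retained; silyl ether, aryl bromide-free ring and ring D are inert.

Step 9
Reactants: 15 (2E)-3-[7-(tert-butyldimethylsilyloxy)-2,2-dimethyl-2H-chromen-6-yl]prop-2-en-1-ol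
Product: 16 (2E)-3-[7-(tert-butyldimethylsilyloxy)-2,2-dimethyl-2H-chromen-6-yl]prop-2-en-1-yl methyl carbonate
Conditions: ClCO2Me, pyridine, CH2Cl2, 0 °C
Reagents that add atoms: methyl chloroformate, COC(=O)Cl
Why: Acylation of the primary allylic alcohol to the linear methyl carbonate, the leaving group that on ionisation releases CO2 and methoxide for the next step.

Step 10
Reactants: 5 1-[2-hydroxy-3-(3-hydroxy-3-methylbutyl)-4,6-bis(triisopropylsilyloxy)phenyl]ethan-1-one; 16 (2E)-3-[7-(tert-butyldimethylsilyloxy)-2,2-dimethyl-2H-chromen-6-yl]prop-2-en-1-yl methyl carbonate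
Product: 17 1-[2-{[(1S)-1-[7-(tert-butyldimethylsilyloxy)-2,2-dimethyl-2H-chromen-6-yl]prop-2-en-1-yl]oxy}-3-(3-hydroxy-3-methylbutyl)-4,6-bis(triisopropylsilyloxy)phenyl]ethan-1-one
Conditions: 5 (1.2 equiv), [Ir(cod)Cl]2 (2.5 mol%), (Sa)-(1,1′-binaphthyl-2,2′-diyl) N,N-bis[(S)-1-(2-methoxyphenyl)ethyl]phosphoramidite (5 mol%), TBD (10 mol%), THF, 25 → 45 °C
Reagents that add atoms: none
Why: Iridium-catalysed asymmetric allylic etherification: the cyclometallated iridium phosphoramidite complex ionises 16 to an allyl complex that the phenoxide of 5 attacks at the aryl-bearing terminus, giving the branched ether, and the (S) configuration at the future C2 is set by the (Sa,Sc,Sc) ligand, whose 2-methoxyphenyl groups are chosen because they tolerate ortho-substituted cinnamyl units. The methoxide released regenerates the phenoxide from 5, so no strong base accumulates and the far less acidic tertiary alcohol stays a spectator.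

Step 11
Reactants: 17 1-[2-{[(1S)-1-[7-(tert-butyldimethylsilyloxy)-2,2-dimethyl-2H-chromen-6-yl]prop-2-en-1-yl]oxy}-3-(3-hydroxy-3-methylbutyl)-4,6-bis(triisopropylsilyloxy)phenyl]ethan-1-one
Product: 18 triethyl{[1-(2-{[(1S)-1-[7-(tert-butyldimethylsilyloxy)-2,2-dimethyl-2H-chromen-6-yl]prop-2-en-1-yl]oxy}-3-[3-methyl-3-(triethylsilyloxy)butyl]-4,6-bis(triisopropylsilyloxy)phenyl)ethenyl]oxy}silane
Conditions: KN(SiMe3)2 (2.3 equiv), THF, −78 °C; Et3SiCl (2.5 equiv), −78 → −20 °C; pH 7 buffer work-up, Et3N-deactivated silica
Reagents that add atoms: triethylsilyl chloride, CC[Si](Cl)(CC)CC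
Why: Deprotonation of the tertiary alcohol and of the methyl ketone, then O-silylation of alkoxide and potassium enolate, should give the terminal silyl enol ether and the tertiary silyl ether in one operation; the conditions contain no Lewis acid and no transition metal, so the ionisable C2–O bond and the C2 configuration should be preserved (the C2–H is far less acidic than the ketone methyl).

Step 12
Reactants: 18 triethyl{[1-(2-{[(1S)-1-[7-(tert-butyldimethylsilyloxy)-2,2-dimethyl-2H-chromen-6-yl]prop-2-en-1-yl]oxy}-3-[3-methyl-3-(triethylsilyloxy)butyl]-4,6-bis(triisopropylsilyloxy)phenyl)ethenyl]oxy}silane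
Product: 19 (2S)-2-[7-(tert-butyldimethylsilyloxy)-2,2-dimethyl-2H-chromen-6-yl]-4-(triethylsilyloxy)-8-[3-methyl-3-(triethylsilyloxy)butyl]-5,7-bis(triisopropylsilyloxy)-2H-chromene
Conditions: second-generation Grubbs catalyst RuCl2(=CHPh)(PCy3)(H2IMes) (10 mol%), 1,4-benzoquinone (20 mol%), toluene (0.005 M), 70 °C, Ar
Reagents that add atoms: none
Why: Ring-closing metathesis of an enol ether–olefin diene: the ruthenium benzylidene should exchange first with the monosubstituted vinyl group on C2, the only unhindered terminal alkene, placing a ruthenium alkylidene on the future C3. Intramolecular (2+2) cycloaddition with the 1-(triethylsilyloxy)vinyl group on C4a and cycloreversion of the ruthenacyclobutane should form C3=C4 and release Ru=CH2, which returns as ethene. The closest known reaction type is the ring-closing metathesis of silyl or alkyl enol ether–alkene dienes to cyclic enol ethers such as 2H-chromenes and 4-silyloxy-1,2-dihydroquinolines. Ring C closes as a six-membered ring by C=C formation between two sp2 carbons held ortho on ring A, with C3 and C4 inside the metallacycle and the two methylene carbons expelled. No stereocentre is created; C2 keeps the (S) configuration from step 10 because its four bonds are not involved, and benzoquinone is added to suppress ruthenium hydride migration of the vinyl double bond toward C2, the one process that would erase it. The step needs initiation at the vinyl group and not at the enol ether (which would give an unreactive oxygen-substituted carbene) and no engagement of ring D; the 1,1-disubstitution and di-ortho flanking of the enol ether secure the first, and the endocyclic, unstrained ring D alkene beside a quaternary carbon secures the second. High dilution should keep the reaction intramolecular.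

Step 13
Reactants: 19 (2S)-2-[7-(tert-butyldimethylsilyloxy)-2,2-dimethyl-2H-chromen-6-yl]-4-(triethylsilyloxy)-8-[3-methyl-3-(triethylsilyloxy)butyl]-5,7-bis(triisopropylsilyloxy)-2H-chromene
Product: 20 (2S)-5,7-dihydroxy-2-(7-hydroxy-2,2-dimethyl-2H-chromen-6-yl)-8-(3-hydroxy-3-methylbutyl)chroman-4-one
Conditions: Bu4NF (8 equiv), AcOH (8 equiv), THF, 0 → 25 °C
Reagents that add atoms: none
Why: Fluoride desilylation buffered by acetic acid: the enol ether is protonated at C3 as it is unmasked, giving the C4 ketone, and the three aryl silyl ethers (two activated by the new ortho/para carbonyl) and the tertiary triethylsilyl ether are cleaved in the same pot. The buffer avoids a free enolate or phenoxide, which could open ring C through the chalcone and racemise C2, and avoids strong acid, which could cyclise the tertiary alcohol onto the C7 hydroxyl or hydrate ring D.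

## Compound list

1 | 1-(2,4,6-trihydroxyphenyl)ethan-1-one | CC(=O)c1c(O)cc(O)cc1O | starting material
2 | 1-bromo-3-methylbut-2-ene | CC(C)=CCBr | starting material
3 | 1-[2,4,6-trihydroxy-3-(3-methylbut-2-en-1-yl)phenyl]ethan-1-one | CC(=O)c1c(O)cc(O)c(CC=C(C)C)c1O | intermediate
4 | 1-[2-hydroxy-3-(3-methylbut-2-en-1-yl)-4,6-bis(triisopropylsilyloxy)phenyl]ethan-1-one | CC(=O)c1c(O[Si](C(C)C)(C(C)C)C(C)C)cc(O[Si](C(C)C)(C(C)C)C(C)C)c(CC=C(C)C)c1O | intermediate
5 | 1-[2-hydroxy-3-(3-hydroxy-3-methylbutyl)-4,6-bis(triisopropylsilyloxy)phenyl]ethan-1-one | CC(=O)c1c(O[Si](C(C)C)(C(C)C)C(C)C)cc(O[Si](C(C)C)(C(C)C)C(C)C)c(CCC(C)(C)O)c1O | intermediate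
6 | 4-bromobenzene-1,3-diol | Oc1ccc(Br)c(O)c1 | starting material
7 | 3-methylbut-2-enoic acid | CC(C)=CC(=O)O | starting material
8 | 1-(5-bromo-2,4-dihydroxyphenyl)-3-methylbut-2-en-1-one | CC(C)=CC(=O)c1cc(Br)c(O)cc1O | intermediate (not isolated)
9 | 6-bromo-7-hydroxy-2,2-dimethylchroman-4-one | CC1(C)CC(=O)c2cc(Br)c(O)cc2O1 | intermediate
10 | 6-bromo-7-(tert-butyldimethylsilyloxy)-2,2-dimethylchroman-4-one | CC1(C)CC(=O)c2cc(Br)c(O[Si](C)(C)C(C)(C)C)cc2O1 | intermediate
11 | 6-bromo-7-(tert-butyldimethylsilyloxy)-2,2-dimethylchroman-4-ol (racemic) | CC1(C)CC(O)c2cc(Br)c(O[Si](C)(C)C(C)(C)C)cc2O1 | intermediate (not isolated)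
12 | (6-bromo-2,2-dimethyl-2H-chromen-7-yl)oxy(tert-butyl)dimethylsilane | CC1(C)C=Cc2cc(Br)c(O[Si](C)(C)C(C)(C)C)cc2O1 | intermediate
13 | methyl prop-2-enoate | C=CC(=O)OC | starting material
14 | methyl (2E)-3-[7-(tert-butyldimethylsilyloxy)-2,2-dimethyl-2H-chromen-6-yl]prop-2-enoate | COC(=O)/C=C/c1cc2c(cc1O[Si](C)(C)C(C)(C)C)OC(C)(C)C=C2 | intermediate
15 | (2E)-3-[7-(tert-butyldimethylsilyloxy)-2,2-dimethyl-2H-chromen-6-yl]prop-2-en-1-ol | OC/C=C/c1cc2c(cc1O[Si](C)(C)C(C)(C)C)OC(C)(C)C=C2 | intermediate
16 | (2E)-3-[7-(tert-butyldimethylsilyloxy)-2,2-dimethyl-2H-chromen-6-yl]prop-2-en-1-yl methyl carbonate | COC(=O)OC/C=C/c1cc2c(cc1O[Si](C)(C)C(C)(C)C)OC(C)(C)C=C2 | intermediate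
17 | 1-[2-{[(1S)-1-[7-(tert-butyldimethylsilyloxy)-2,2-dimethyl-2H-chromen-6-yl]prop-2-en-1-yl]oxy}-3-(3-hydroxy-3-methylbutyl)-4,6-bis(triisopropylsilyloxy)phenyl]ethan-1-one | CC(=O)c1c(O[Si](C(C)C)(C(C)C)C(C)C)cc(O[Si](C(C)C)(C(C)C)C(C)C)c(CCC(C)(C)O)c1O[C@H](c1cc2c(cc1O[Si](C)(C)C(C)(C)C)OC(C)(C)C=C2)C=C | intermediate
18 | triethyl{[1-(2-{[(1S)-1-[7-(tert-butyldimethylsilyloxy)-2,2-dimethyl-2H-chromen-6-yl]prop-2-en-1-yl]oxy}-3-[3-methyl-3-(triethylsilyloxy)butyl]-4,6-bis(triisopropylsilyloxy)phenyl)ethenyl]oxy}silane | C=C(O[Si](CC)(CC)CC)c1c(O[Si](C(C)C)(C(C)C)C(C)C)cc(O[Si](C(C)C)(C(C)C)C(C)C)c(CCC(C)(C)O[Si](CC)(CC)CC)c1O[C@H](c1cc2c(cc1O[Si](C)(C)C(C)(C)C)OC(C)(C)C=C2)C=C | intermediate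
19 | (2S)-2-[7-(tert-butyldimethylsilyloxy)-2,2-dimethyl-2H-chromen-6-yl]-4-(triethylsilyloxy)-8-[3-methyl-3-(triethylsilyloxy)butyl]-5,7-bis(triisopropylsilyloxy)-2H-chromene | CC(C)(O[Si](CC)(CC)CC)CCc1c(O[Si](C(C)C)(C(C)C)C(C)C)cc(O[Si](C(C)C)(C(C)C)C(C)C)c2c1O[C@H](c1cc3c(cc1O[Si](C)(C)C(C)(C)C)OC(C)(C)C=C3)C=C2O[Si](CC)(CC)CC | intermediate
20 | (2S)-5,7-dihydroxy-2-(7-hydroxy-2,2-dimethyl-2H-chromen-6-yl)-8-(3-hydroxy-3-methylbutyl)chroman-4-one | CC(C)(O)CCc1c(O)cc(O)c2c1O[C@H](c1cc3c(cc1O)OC(C)(C)C=C3)CC2=O | target

## Step count and least certain steps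

Total step count: 13 (steps 1–3 ring A half, steps 4–9 ring B half, steps 10–13 union and completion). Longest linear sequence: 10 steps (steps 4–13, from 6).

Step 12 (key step). The most likely failure is that the ruthenium alkylidene on C3 does not engage the crowded silyl enol ether, which is flanked by the C5 silyl ether and the C8a ether. Intermolecular cross-metathesis of the vinyl groups, ruthenium hydride migration of the vinyl double bond, or protodesilylation of the enol ether by adventitious acid would then take over. The fallback gives up the C3=C4 closure and sets C2 by asymmetric conjugate arylation of a chromone. It sets out from 5 and 12 and returns at 20.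
- Condensation of 5 with Me2NCH(OMe)2 would give the enaminone F1, and brief acid treatment would close it to the chromone F2.
- Bromine–lithium exchange on 12 (n-BuLi, −78 °C), B(Oi-Pr)3 and aqueous work-up would give the arylboronic acid F3.
- Conjugate addition of F3 to F2 under Pd(OCOCF3)2 (divalent palladium) with the enantiomer of tert-butyl pyridine–oxazoline ligand that leads to the (2S) product would give the protected flavanone F4.
- Buffered Bu4NF/AcOH, as in step 13, would then give 20.

Step 10. The most likely failure is slow attack of the di-ortho-substituted, hydrogen-bonded phenoxide on an allyl terminus that is itself shielded by the ortho silyloxy group. This would divert material to the linear ether, or erode the enantiomeric purity through re-ionisation of the branched product. The fallback replaces catalytic allylic substitution by displacement with inversion at a preformed stereocentre. It sets out from 12 (with 5) and returns at 17.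
- Bromine–lithium exchange on 12 and quenching with DMF would give the aldehyde F5.
- Catalytic enantioselective addition of a vinylzinc reagent, (CH2=CH)2Zn, under a chiral amino alcohol would give the (R)-allylic alcohol F6.
- Mitsunobu coupling of F6 with 5 (PPh3, DIAD, toluene, −20 → 0 °C) would give 17 with inversion. Low temperature and a non-polar solvent are needed to hold back ionisation of this electron-rich benzylic alcohol.

Step 2 (and the low selectivity of step 1). The most likely failure is silylation at the C2 hydroxyl instead of the C6 hydroxyl, which would leave the wrong phenol free and lead to the C6-alkyl regioisomer; in step 1, over-alkylation and O-alkylation may lower throughput. The fallback introduces the prenyl group by aromatic Claisen rearrangement, where the position is dictated by the one free, chelated hydroxyl. It sets out from 1 and returns at 4, bypassing steps 1 and 2 at the cost of two extra steps.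
- Bis-silylation of symmetric 1 (TIPSCl, imidazole) would give the 4,6-bis(silyl) ether F7.
- O-alkylation with 3-chloro-3-methylbut-1-yne (DBU, CuCl2 catalytic, MeCN) would give the propargyl ether F8.
- Semihydrogenation (H2, Pd/CaCO3 poisoned with Pb(OAc)2, quinoline) would give the 1,1-dimethylallyl ether F9.
- Heating F9 at about 120 °C would give 4 by (3,3)-sigmatropic shift to the only free ortho carbon.

Step 13. The most likely failure is opening of ring C through a transient enolate or phenoxide, with partial racemisation at C2, or incomplete cleavage of the tertiary triethylsilyl ether under the buffered conditions. The fallback separates ketone release from phenol release. It sets out from 19 and returns at 20.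
- Mild acidic methanolysis (PPTS, MeOH/CH2Cl2, 0 °C) would hydrolyse only the enol ether, by protonation at C3, to the fully silylated flavanone F10, without any enolate being formed.
- The remaining silyl ethers would then be removed with Et3N·3HF in THF, a nearly neutral fluoride source, to give 20.

## Further compounds

F1 | step 12 | (2E)-3-(dimethylamino)-1-[2-hydroxy-3-(3-hydroxy-3-methylbutyl)-4,6-bis(triisopropylsilyloxy)phenyl]prop-2-en-1-one | CN(C)/C=C/C(=O)c1c(O[Si](C(C)C)(C(C)C)C(C)C)cc(O[Si](C(C)C)(C(C)C)C(C)C)c(CCC(C)(C)O)c1O
F2 | step 12 | 8-(3-hydroxy-3-methylbutyl)-5,7-bis(triisopropylsilyloxy)-4H-chromen-4-one | CC(C)(O)CCc1c(O[Si](C(C)C)(C(C)C)C(C)C)cc(O[Si](C(C)C)(C(C)C)C(C)C)c2c1OC=CC2=O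
F3 | step 12 | [7-(tert-butyldimethylsilyloxy)-2,2-dimethyl-2H-chromen-6-yl]boronic acid | CC1(C)C=Cc2cc(B(O)O)c(O[Si](C)(C)C(C)(C)C)cc2O1
F4 | step 12 | (2S)-2-[7-(tert-butyldimethylsilyloxy)-2,2-dimethyl-2H-chromen-6-yl]-8-(3-hydroxy-3-methylbutyl)-5,7-bis(triisopropylsilyloxy)chroman-4-one | CC(C)(O)CCc1c(O[Si](C(C)C)(C(C)C)C(C)C)cc(O[Si](C(C)C)(C(C)C)C(C)C)c2c1O[C@H](c1cc3c(cc1O[Si](C)(C)C(C)(C)C)OC(C)(C)C=C3)CC2=O
F5 | step 10 | 7-(tert-butyldimethylsilyloxy)-2,2-dimethyl-2H-chromene-6-carbaldehyde | CC1(C)C=Cc2cc(C=O)c(O[Si](C)(C)C(C)(C)C)cc2O1
F6 | step 10 | (1R)-1-[7-(tert-butyldimethylsilyloxy)-2,2-dimethyl-2H-chromen-6-yl]prop-2-en-1-ol | O[C@@H](c1cc2c(cc1O[Si](C)(C)C(C)(C)C)OC(C)(C)C=C2)C=C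
F7 | step 2 | 1-[2-hydroxy-4,6-bis(triisopropylsilyloxy)phenyl]ethan-1-one | CC(=O)c1c(O)cc(O[Si](C(C)C)(C(C)C)C(C)C)cc1O[Si](C(C)C)(C(C)C)C(C)C
F8 | step 2 | 1-[2-(2-methylbut-3-yn-2-yloxy)-4,6-bis(triisopropylsilyloxy)phenyl]ethan-1-one | CC(=O)c1c(OC(C)(C)C#C)cc(O[Si](C(C)C)(C(C)C)C(C)C)cc1O[Si](C(C)C)(C(C)C)C(C)C
F9 | step 2 | 1-[2-(2-methylbut-3-en-2-yloxy)-4,6-bis(triisopropylsilyloxy)phenyl]ethan-1-one | CC(=O)c1c(OC(C)(C)C=C)cc(O[Si](C(C)C)(C(C)C)C(C)C)cc1O[Si](C(C)C)(C(C)C)C(C)C
F10 | step 13 | (2S)-2-[7-(tert-butyldimethylsilyloxy)-2,2-dimethyl-2H-chromen-6-yl]-8-[3-methyl-3-(triethylsilyloxy)butyl]-5,7-bis(triisopropylsilyloxy)chroman-4-one | CC(C)(O[Si](CC)(CC)CC)CCc1c(O[Si](C(C)C)(C(C)C)C(C)C)cc(O[Si](C(C)C)(C(C)C)C(C)C)c2c1O[C@H](c1cc3c(cc1O[Si](C)(C)C(C)(C)C)OC(C)(C)C=C3)CC2=O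
A1 | alternative 1 | (2S)-2-[7-(allyloxy)-2,2-dimethyl-2H-chromen-6-yl]-5,7-dihydroxy-8-[3-methyl-3-(triethylsilyloxy)butyl]chroman-4-one | CC(C)(O[Si](CC)(CC)CC)CCc1c(O)cc(O)c2c1O[C@H](c1cc3c(cc1OCC=C)OC(C)(C)C=C3)CC2=O
A2 | alternative 1 | (2S)-2-[7-(allyloxy)-2,2-dimethyl-2H-chromen-6-yl]-5-(4-methylphenylsulfinyl)-2,3-dihydro-4H-pyran-4-one | O=C1C[C@@H](c2cc3c(cc2OCC=C)OC(C)(C)C=C3)OC=C1S(=O)c1ccc(C)cc1
A3 | alternative 1 | 1-methoxy-7-methyl-7-(triethylsilyloxy)-1,3-bis(trimethylsilyloxy)octa-1,3-diene | COC(O[Si](C)(C)C)=CC(O[Si](C)(C)C)=CCCC(C)(C)O[Si](CC)(CC)CC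
A4 | alternative 2 | (2S)-5,7-bis(tert-butyldimethylsilyloxy)-2-[7-(tert-butyldimethylsilyloxy)-2,2-dimethyl-2H-chromen-6-yl]-8-(3-hydroxy-3-methylbutyl)chroman-4-one | CC(C)(O)CCc1c(O[Si](C)(C)C(C)(C)C)cc(O[Si](C)(C)C(C)(C)C)c2c1O[C@H](c1cc3c(cc1O[Si](C)(C)C(C)(C)C)OC(C)(C)C=C3)CC2=O
A5 | alternative 2 | (2S)-5,7-bis(tert-butyldimethylsilyloxy)-2-[2-(tert-butyldimethylsilyloxy)-4-(2-methylbut-3-yn-2-yloxy)phenyl]-8-(3-hydroxy-3-methylbutyl)chroman-4-one | CC(C)(O)CCc1c(O[Si](C)(C)C(C)(C)C)cc(O[Si](C)(C)C(C)(C)C)c2c1O[C@H](c1ccc(OC(C)(C)C#C)cc1O[Si](C)(C)C(C)(C)C)CC2=O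
A6 | alternative 3 | (2S)-2,4-cis-5,7-bis(allyloxy)-2-(7-hydroxy-2,2-dimethyl-2H-chromen-6-yl)-8-(3-hydroxy-3-methylbutyl)-4-methoxychroman | CC(C)(O)CCc1c(OCC=C)cc(OCC=C)c2c1O[C@H](c1cc3c(cc1O)OC(C)(C)C=C3)C[C@@H]2OC
A7 | alternative 3 | 4,6-bis(allyloxy)-2-hydroxy-3-(3-hydroxy-3-methylbutyl)benzaldehyde | CC(C)(O)CCc1c(OCC=C)cc(OCC=C)c(C=O)c1O
A8 | alternative 3 | 6-ethenyl-2,2-dimethyl-2H-chromen-7-ol | C=Cc1cc2c(cc1O)OC(C)(C)C=C2
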